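**Plan**
- Ring B numbering: C1' bears ring C, C2' the pyran CH=, C3' the pyran O, C4' OH, C5' H, C6' the 1,1-dimethylallyl group.
- Retrosynthetic cuts, in order: the four MOM masks; ring D (the pyran on ring B) at C2'–CH= and O3'–CMe2 together, giving a 2'-bromo-3'-phenol and 3,3-dimethylcyclopropene; the C6'–CMe2 bond by a retro para-Claisen–Cope shift to the O3' 1,1-dimethylallyl ether; ring C at O1–C2 and C3–O (Algar–Flynn–Oyamada) and at Cα=Cβ (Claisen–Schmidt).
- Enabling feature: O3' of ring B has both ortho carbons substituted (C2', C4') and its para carbon C6' carries the 1,1-dimethylallyl group. C2' and O3' are ortho neighbours spanned by a CH=CH–CMe2 unit, which is an isomer of 3,3-dimethylcyclopropene with one CH–CMe2 ring bond opened.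
- Helper: one bromine at C2', bought with the aldehyde. It first blocks the ortho site so the allyl group must travel from O3' to C6'. It then marks the most crowded carbon of ring B for the strain-driven [3+3] annulation and leaves as bromide.
- Forward order: ring A ketone (C8 prenyl in place) + ring B aldehyde → chalcone → ring C → C6' side chain → ring D → MOM removal. The 2',6'-crowding is built only after the C2–C1' bond exists.
- Stereochemistry: the target has no stereocentre. The chalcone E-alkene is consumed and the ring D alkene is cis by ring constraint.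

Key step: step 13

Assumption: 3,3-dimethylcyclopropene 22 is treated as not purchasable. It is made in steps 11 and 12 and handled as a cold stock solution because of its low boiling point.

Step 1
Reactants: 1 2,4,6-trihydroxyacetophenone; 2 prenyl bromide (1-bromo-3-methylbut-2-ene)
Product: 3 2,4,6-trihydroxy-3-(3-methylbut-2-enyl)acetophenone
Conditions: DBU, THF, rt
Reagents that add atoms: none
Why: Base-mediated C-prenylation of the ambident phloroglucinol-type phenoxide is the standard entry to 3-prenylphloroacetophenone, and one equivalent of halide limits double alkylation.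

Step 2
Reactants: 3 2,4,6-trihydroxy-3-(3-methylbut-2-enyl)acetophenone
Product: 4 1-[2-hydroxy-4,6-bis(methoxymethoxy)-3-(3-methylbut-2-enyl)phenyl]ethanone
Conditions: MOMCl (2.2 equiv), i-Pr2NEt, CH2Cl2, 0 °C to rt
Reagents that add atoms: chloromethyl methyl ether (MOMCl), COCCl
Why: In this MOM protection (O-alkylation) the 4-OH and the less hindered 6-OH should react, while the 2-OH, flanked by the prenyl group and hydrogen-bonded to the acetyl group, stays free and so becomes O1 with the prenyl carbon as C8.

Step 3
Reactants: 5 2-bromo-3-hydroxy-4-methoxybenzaldehyde (2-bromoisovanillin)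
Product: 6 2-bromo-3,4-dihydroxybenzaldehyde
Conditions: BBr3, CH2Cl2, −78 °C to rt; then H2O
Reagents that add atoms: none
Why: Lewis-acid cleavage of the aryl methyl ether removes a group that could not be taken off later, at a stage with no acid-sensitive alkene, and the aldehyde and aryl bromide tolerate it.

Step 4
Reactants: 6 2-bromo-3,4-dihydroxybenzaldehyde
Product: 7 2-bromo-3-hydroxy-4-(methoxymethoxy)benzaldehyde
Conditions: MOMCl (1.0 equiv), K2CO3 (1.0 equiv), acetone, 0 °C to rt
Reagents that add atoms: chloromethyl methyl ether (MOMCl), COCCl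
Why: Selective mono-O-alkylation should work because the 4-OH is para to the formyl group and therefore the more acidic, so one equivalent of weak base ionises it preferentially, as is established for protocatechualdehyde.

Step 5
Reactants: 8 2-methylbut-3-en-2-ol
Product: 9 methyl 2-methylbut-3-en-2-yl carbonate
Conditions: n-BuLi, THF, −78 °C; ClCO2Me, −78 to 0 °C
Reagents that add atoms: methyl chloroformate, COC(=O)Cl
Why: Acylation of the lithium alkoxide with a chloroformate gives the tertiary allylic carbonate, the usual precursor of the 1,1-dimethylallylpalladium cation.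

Step 6
Reactants: 7 2-bromo-3-hydroxy-4-(methoxymethoxy)benzaldehyde; 9 methyl 2-methylbut-3-en-2-yl carbonate
Product: 10 2-bromo-4-(methoxymethoxy)-3-(2-methylbut-3-en-2-yloxy)benzaldehyde
Conditions: Pd(PPh3)4 (5 mol %), THF, 0 °C
Reagents that add atoms: none
Why: In this Tsuji–Trost O-allylation zerovalent palladium ionises the carbonate and, under kinetic control, the phenoxide attacks the more substituted allyl terminus, a reaction known for hindered catechol-type phenols, while the C–Br bond is inert to this catalyst at 0 °C.

Step 7
Reactants: 4 1-[2-hydroxy-4,6-bis(methoxymethoxy)-3-(3-methylbut-2-enyl)phenyl]ethanone; 10 2-bromo-4-(methoxymethoxy)-3-(2-methylbut-3-en-2-yloxy)benzaldehyde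
Product: 11 (E)-3-[2-bromo-4-(methoxymethoxy)-3-(2-methylbut-3-en-2-yloxy)phenyl]-1-[2-hydroxy-4,6-bis(methoxymethoxy)-3-(3-methylbut-2-enyl)phenyl]prop-2-en-1-one
Conditions: KOH, EtOH/H2O, rt
Reagents that add atoms: none
Why: The Claisen–Schmidt condensation of a non-enolisable, mono-ortho-substituted aldehyde gives the E-enone through E1cB dehydration, and the MOM ethers and the tertiary allyl ether are stable to base.

Step 8
Reactants: 11 the chalcone of step 7
Product: 13 2-[2-bromo-4-(methoxymethoxy)-3-(2-methylbut-3-en-2-yloxy)phenyl]-3-hydroxy-5,7-bis(methoxymethoxy)-8-(3-methylbut-2-enyl)chromen-4-one, via trans-dihydroflavonol 12 (not isolated)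
Conditions: 30% H2O2, NaOH, MeOH, 0 °C to rt; NH4Cl work-up
Reagents that add atoms: hydrogen peroxide, OO
Why: In the Algar–Flynn–Oyamada reaction nucleophilic peroxide attacks only the enone, the 2'-phenoxide closes ring C at the β-carbon, and 12 is oxidised in situ to the flavonol, as precedented for 4',6'-bis(methoxymethoxy)chalcones; isolated alkenes are untouched.

Step 9
Reactants: 13 the flavonol of step 8
Product: 14 2-[2-bromo-4-(methoxymethoxy)-3-(2-methylbut-3-en-2-yloxy)phenyl]-3,5,7-tris(methoxymethoxy)-8-(3-methylbut-2-enyl)chromen-4-one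
Conditions: MOMCl, i-Pr2NEt, CH2Cl2, 0 °C to rt
Reagents that add atoms: chloromethyl methyl ether (MOMCl), COCCl
Why: MOM protection of the enolic 3-OH ensures that O3' will be the only free hydroxyl once the next step has released it.

Step 10
Reactants: 14 the tetra-ether of step 9
Product: 17 2-[2-bromo-3-hydroxy-4-(methoxymethoxy)-6-(2-methylbut-3-en-2-yl)phenyl]-3,5,7-tris(methoxymethoxy)-8-(3-methylbut-2-enyl)chromen-4-one, via ortho-dienone 15 (not isolated), via para-dienone 16 (not isolated)
Conditions: DMF, 120 °C, argon
Reagents that add atoms: none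
Why: In this para-Claisen rearrangement (aromatic Claisen then Cope) both carbons ortho to O3' are blocked, so the first [3,3] shift gives the non-enolisable dienone 15 (migration onto an oxygen-bearing ortho carbon is known for catechol 1,1-dimethylallyl ethers at this temperature), the second [3,3] shift delivers the group to C6' with the 1,1-dimethylallyl connectivity restored by double inversion (16), and tautomerisation frees O3'–H.

Step 11
Reactants: 18 3-methylbut-2-enal (prenal); 19 4-methylbenzenesulfonohydrazide
Product: 20 (E)-N'-(3-methylbut-2-enylidene)-4-methylbenzenesulfonohydrazide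
Conditions: MeOH, rt
Reagents that add atoms: none
Why: Hydrazone condensation of an enal with tosylhydrazide is fast, and the product normally crystallises from the medium.

Step 12
Reactants: 20 prenal tosylhydrazone
Product: 22 3,3-dimethylcyclopropene, via 1-diazo-3-methylbut-2-ene 21 (not isolated)
Conditions: NaOMe, diglyme, 130–150 °C, N2 sweep, product condensed at −78 °C
Reagents that add atoms: none
Why: In the aprotic Bamford–Stevens reaction the sodium salt loses sulfinate to give 21, which loses N2, and the alkenylcarbene closes to the cyclopropene, a classical entry to 3,3-dialkylcyclopropenes in which the volatile product leaves the hot zone as it forms.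

Step 13
Reactants: 17 the 2'-bromo-3'-phenol of step 10; 22 3,3-dimethylcyclopropene
Product: 24 2-[8-(methoxymethoxy)-2,2-dimethyl-6-(2-methylbut-3-en-2-yl)-2H-chromen-5-yl]-3,5,7-tris(methoxymethoxy)-8-(3-methylbut-2-enyl)chromen-4-one, via allylpalladium bromide 23 (not isolated)
Conditions: 22 (5 equiv, cold dioxane solution, added in portions), Pd(OAc)2 (10 mol %), SPhos (20 mol %), Cs2CO3 (2.5 equiv), 1,4-dioxane, sealed tube, 70 °C
Reagents that add atoms: none
Why: Proposed new method: zerovalent palladium (formed in situ) inserts into the C2'–Br bond of 17, the arylpalladium bromide adds syn across the strained C=C of 22, and the resulting cyclopropylpalladium, which has no syn β-hydrogen, sheds the remaining ring strain by cleaving the bond between the aryl-bearing carbon and CMe2 to give the 1-aryl-3,3-dimethylallylpalladium species 23. After π–σ–π equilibration the caesium phenoxide O3' attacks the CMe2 terminus, which closes ring D and returns zerovalent palladium, so the C2'–CH and O3'–CMe2 bonds arise in one catalytic turnover with bromide as the only loss. The closest known reaction types are the heteroannulation of o-halophenols with 1,3-dienes or allenes through π-allylpalladium phenoxides, the [Cp*RhCl2]2-catalysed [3+3] annulation of N-phenoxyacetamides with 3,3-disubstituted cyclopropenes to 2H-chromenes, and the aryl halide/alkenylcarbene/π-allylpalladium/nucleophile cascades, and ring opening of cyclopropylpalladium intermediates is itself documented. Ring D closes as a six-membered ring by intramolecular allylic substitution with all three allyl carbons becoming ring members (6-endo mode); attack at the benzylic terminus would need a four-membered ring and is excluded, so ring size sets the regiochemistry, and no stereocentre forms because the new ring alkene can only be cis. Site selectivity rests on the bromine, which marks C2' although it is the most crowded carbon of ring B; selectivity among oxygens rests on O3' being the only free hydroxyl (O3, O5, O7 and O4' are MOM ethers); selectivity among alkenes rests on strain, since the vinyl group next to a quaternary carbon and the trisubstituted prenyl alkene insert far more slowly than a cyclopropene. Leakage by β-hydride loss from 23 or by Heck-type retention of the three-membered ring would give isomers of 24 that can still drain to it by hydrogen shift to the o-quinone methide and oxa-6π closure.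

Step 14
Reactants: 24 the tetra-MOM ether of step 13
Product: 25 3,5,7-trihydroxy-2-[8-hydroxy-2,2-dimethyl-6-(2-methylbut-3-en-2-yl)-2H-chromen-5-yl]-8-(3-methylbut-2-enyl)chromen-4-one (CNP0241222.0)
Conditions: HCl (3 M aq), MeOH, 45 °C
Reagents that add atoms: none
Why: Acid-catalysed acetal exchange with methanol removes all four MOM groups under conditions that are standard for prenylated flavonoids, with mild acid and short exposure to avoid cyclisation of the C8 prenyl group onto O7.

**Compound list**
1 | 2,4,6-trihydroxyacetophenone | CC(=O)c1c(O)cc(O)cc1O | starting material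
2 | prenyl bromide | CC(C)=CCBr | starting material
3 | 2,4,6-trihydroxy-3-(3-methylbut-2-enyl)acetophenone | CC(=O)c1c(O)cc(O)c(CC=C(C)C)c1O | intermediate
4 | 1-[2-hydroxy-4,6-bis(methoxymethoxy)-3-(3-methylbut-2-enyl)phenyl]ethanone | CC(=O)c1c(OCOC)cc(OCOC)c(CC=C(C)C)c1O | intermediate
5 | 2-bromo-3-hydroxy-4-methoxybenzaldehyde | COc1ccc(C=O)c(Br)c1O | starting material
6 | 2-bromo-3,4-dihydroxybenzaldehyde | O=Cc1ccc(O)c(O)c1Br | intermediate
7 | 2-bromo-3-hydroxy-4-(methoxymethoxy)benzaldehyde | COCOc1ccc(C=O)c(Br)c1O | intermediate
8 | 2-methylbut-3-en-2-ol | C=CC(C)(C)O | starting material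
9 | methyl 2-methylbut-3-en-2-yl carbonate | C=CC(C)(C)OC(=O)OC | intermediate
10 | 2-bromo-4-(methoxymethoxy)-3-(2-methylbut-3-en-2-yloxy)benzaldehyde | COCOc1ccc(C=O)c(Br)c1OC(C)(C)C=C | intermediate
11 | (E)-chalcone from 4 and 10 | COCOc1ccc(/C=C/C(=O)c2c(O)c(CC=C(C)C)c(OCOC)cc2OCOC)c(Br)c1OC(C)(C)C=C | intermediate
12 | rac-trans-2,3-dihydroflavonol (one enantiomer drawn, not isolated) | C=CC(C)(C)Oc1c(OCOC)ccc([C@@H]2[C@H](C(=O)c3c(OCOC)cc(OCOC)c(CC=C(C)C)c3O2)O)c1Br | intermediate
13 | 3-hydroxyflavone with 2'-Br, 3'-O-(1,1-dimethylallyl), 4',5,7-tri-OMOM, 8-prenyl | COCOc1ccc(-c2oc3c(CC=C(C)C)c(OCOC)cc(OCOC)c3c(=O)c2O)c(Br)c1OC(C)(C)C=C | intermediate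
14 | 3-O-MOM ether of 13 | COCOc1ccc(-c2oc3c(CC=C(C)C)c(OCOC)cc(OCOC)c3c(=O)c2OCOC)c(Br)c1OC(C)(C)C=C | intermediate
15 | ring B cyclohexa-2,4-dienone with prenyl and OMOM on C4' (racemic, not isolated) | COCOC1(CC=C(C)C)C=CC(c2oc3c(CC=C(C)C)c(OCOC)cc(OCOC)c3c(=O)c2OCOC)=C(Br)C1=O | intermediate
16 | ring B cyclohexa-2,5-dienone with H and 1,1-dimethylallyl on C6' (racemic, not isolated) | C=CC(C)(C)C1C=C(OCOC)C(=O)C(Br)=C1c1oc2c(CC=C(C)C)c(OCOC)cc(OCOC)c2c(=O)c1OCOC | intermediate
17 | 2'-bromo-3'-hydroxy-6'-(1,1-dimethylallyl) flavone, 3,5,7,4'-tetra-OMOM, 8-prenyl | C=CC(C)(C)c1cc(OCOC)c(O)c(Br)c1-c1oc2c(CC=C(C)C)c(OCOC)cc(OCOC)c2c(=O)c1OCOC | intermediate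
18 | 3-methylbut-2-enal | CC(C)=CC=O | starting material
19 | 4-methylbenzenesulfonohydrazide | Cc1ccc(S(=O)(=O)NN)cc1 | starting material
20 | prenal tosylhydrazone | CC(C)=C/C=N/NS(=O)(=O)c1ccc(C)cc1 | intermediate
21 | 1-diazo-3-methylbut-2-ene (not isolated) | CC(C)=CC=[N+]=[N-] | intermediate
22 | 3,3-dimethylcyclopropene | CC1(C)C=C1 | intermediate
23 | 1-aryl-3,3-dimethylallylpalladium bromide (σ-form drawn, phosphine omitted, not isolated) | C=CC(C)(C)c1cc(OCOC)c(O)c(C=CC(C)(C)[Pd]Br)c1-c1oc2c(CC=C(C)C)c(OCOC)cc(OCOC)c2c(=O)c1OCOC | intermediate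
24 | tetra-MOM ether of the target | C=CC(C)(C)c1cc(OCOC)c2c(c1-c1oc3c(CC=C(C)C)c(OCOC)cc(OCOC)c3c(=O)c1OCOC)C=CC(C)(C)O2 | intermediate
25 | CNP0241222.0 | C=CC(C)(C)c1cc(O)c2c(c1-c1oc3c(CC=C(C)C)c(O)cc(O)c3c(=O)c1O)C=CC(C)(C)O2 | target

**Step count**
Total step count: 14.
Longest linear sequence: 9 steps (5 → 6 → 7 → 10 → 11 → 13 → 14 → 17 → 24 → 25; steps 3, 4, 6, 7, 8, 9, 10, 13, 14).

**Steps most likely to fail**
1. Step 13 (labelled step).
   - What may go wrong: palladium-catalysed oligomerisation of the cyclopropene may outrun the slow oxidative addition at the crowded, electron-rich C2'–Br bond. C–O bond formation may occur before the three-membered ring opens. Protodebromination is also possible.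
   - Fallback, from 17 to 24: a Mizoroki–Heck reaction of 17 with 2-methylbut-3-en-2-ol 8 (Pd(OAc)2, P(o-tol)3, Et3N, DMF, 100 °C) should give the (E)-2'-(3-hydroxy-3-methylbut-1-enyl)phenol F1. PPTS in warm toluene then ionises the tertiary styryl-allylic alcohol, O3' captures the cation at CMe2, and the route is rejoined at 24. The two bonds are then made in two separate known operations.
2. Step 10.
   - What may go wrong: the tertiary allylic ether may ionise with loss of isoprene. Bromine may be lost or migrate if the first shift goes to C2'. The Cope shift next to ring C may be sluggish.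
   - Fallback, from 14 to 17: Pd(PPh3)4 and morpholine (THF, rt) remove the 1,1-dimethylallyl group to give the 2'-bromo-3'-phenol F2. I2/NaHCO3 (THF/H2O) iodinates the phenoxide ring at its only open activated position, para to O3', to give the 6'-iodide F3. A chemoselective (C–I before C–Br), γ-selective Suzuki–Miyaura coupling with prenylboronic acid pinacol ester (Pd(OAc)2, a γ-directing biarylphosphine, K3PO4, THF/H2O) installs the 1,1-dimethylallyl group and rejoins the route at 17.
3. Step 8.
   - What may go wrong: ring closure may be diverted into the five-membered (aurone) manifold, which a 6'-alkoxy group favours, and oxidation of the dihydroflavonol may be incomplete.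
   - Fallback, from 11 to 13: NaOAc in refluxing EtOH closes the oxa-Michael ring to the racemic flavanone F4. DDQ in dioxane at 80 °C dehydrogenates it to the flavone F5. C3-lithiation with LDA (THF, −78 °C), trapping with B(OMe)3 and oxidation with H2O2/AcOH install the 3-hydroxyl and rejoin the route at 13.

**Further compounds**
F1 | step 13 | (E)-2'-(3-hydroxy-3-methylbut-1-enyl)-3'-hydroxy analogue of 17 | C=CC(C)(C)c1cc(OCOC)c(O)c(/C=C/C(C)(C)O)c1-c1oc2c(CC=C(C)C)c(OCOC)cc(OCOC)c2c(=O)c1OCOC
F2 | step 10 | 2-[2-bromo-3-hydroxy-4-(methoxymethoxy)phenyl]-3,5,7-tris(methoxymethoxy)-8-(3-methylbut-2-enyl)chromen-4-one | COCOc1ccc(-c2oc3c(CC=C(C)C)c(OCOC)cc(OCOC)c3c(=O)c2OCOC)c(Br)c1O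
F3 | step 10 | 2-[2-bromo-3-hydroxy-6-iodo-4-(methoxymethoxy)phenyl]-3,5,7-tris(methoxymethoxy)-8-(3-methylbut-2-enyl)chromen-4-one | COCOc1cc(I)c(-c2oc3c(CC=C(C)C)c(OCOC)cc(OCOC)c3c(=O)c2OCOC)c(Br)c1O
F4 | step 8 | racemic flavanone isomer of 11 | COCOc1ccc(C2CC(=O)c3c(OCOC)cc(OCOC)c(CC=C(C)C)c3O2)c(Br)c1OC(C)(C)C=C
F5 | step 8 | flavone (3-deoxy analogue of 13) | COCOc1ccc(-c2cc(=O)c3c(OCOC)cc(OCOC)c(CC=C(C)C)c3o2)c(Br)c1OC(C)(C)C=C
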